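The tetralin is cut at C1–C8a and C1 is rejoined, on paper, to C4. C1 (bearing the guaiacyl ring) and C4 (the ring CH2) are both benzylic and lie 1,4 to each other across C2–C3, so ring B is a constitutional isomer of a head-to-head 1,2-diarylcyclobutane built from C1, C2, C3 and C4.
That cyclobutane is cut at C2–C3 and C1–C4 into a ferulate ester (C1, C2, C9) and a protected sinapyl alcohol (C4, C3, C9').
Forward, the two arylpropene halves are made in one and two steps. The four-membered ring closes first in a crossed [2+2] photocycloaddition, and ring B arises next when C1–C4 breaks, C1 bonds to C8a and C4 takes up hydrogen.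
C2 is set by a chiral Lewis acid on the ferulate carbonyl, and C3 follows from C2 in the same bond formation. The cyclobutane configurations at C1 and C4 are sacrificial, and the final C1 centre is set trans to C2 when ring B closes.
Hydride reduction of C9 and removal of three protecting groups complete the synthesis.

Key step: step 4

Assumption: the sense of induction of the oxazaborolidine is carried over from terminal styrenes. The (S)-prolinol-derived catalyst is written, and its equally available enantiomer would be used if the opposite cyclobutane enantiomer were favoured.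

Step 1
Reactants: 1 4-(benzyloxy)-3-methoxybenzaldehyde (O-benzylvanillin)
Product: 2 methyl (E)-3-[4-(benzyloxy)-3-methoxyphenyl]prop-2-enoate (methyl O-benzylferulate)
Conditions: Ph3P=CHCO2Me (1.1 equiv), toluene, 80 °C
Reagents that add atoms: methyl (triphenylphosphoranylidene)acetate, COC(=O)C=P(c1ccccc1)(c1ccccc1)c1ccccc1
Why: Wittig olefination of an aromatic aldehyde with a stabilised ylide should give the E-cinnamate, and the benzyl ether is inert.

Step 2
Reactants: 3 4-bromo-2,6-dimethoxyphenol
Product: 4 4-bromo-2,6-dimethoxyphenyl pivalate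
Conditions: PivCl (1.2 equiv), Et3N (1.5 equiv), DMAP (cat.), CH2Cl2, 0 °C to rt
Reagents that add atoms: pivaloyl chloride, CC(C)(C)C(=O)Cl
Why: DMAP-catalysed O-acylation of a phenol installs an electron-withdrawing group on the later C7 oxygen that is hindered enough to survive steps 3 to 5.

Step 3
Reactants: 4 4-bromo-2,6-dimethoxyphenyl pivalate; 5 (E)-tert-butyldimethyl{[3-(4,4,5,5-tetramethyl-1,3,2-dioxaborolan-2-yl)prop-2-en-1-yl]oxy}silane
Product: 6 4-[(E)-3-{[tert-butyl(dimethyl)silyl]oxy}prop-1-en-1-yl]-2,6-dimethoxyphenyl pivalate (sinapyl alcohol, primary TBS ether, phenol pivalate)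
Conditions: Pd(dppf)Cl2 (3 mol %), K3PO4 (2 equiv), THF/H2O (10:1), 60 °C
Reagents that add atoms: none
Why: Suzuki–Miyaura coupling of an unhindered aryl bromide with an (E)-alkenylboronate keeps the alkene geometry, and the flanked aryl pivalate and the silyl ether should tolerate the mild phosphate base.

Step 4
Reactants: 2 methyl O-benzylferulate; 6 sinapyl alcohol TBS ether pivalate
Product: 7 methyl (1R,2S,3S,4R)-2-[4-(benzyloxy)-3-methoxyphenyl]-4-{[(tert-butyldimethylsilyl)oxy]methyl}-3-[3,5-dimethoxy-4-(pivaloyloxy)phenyl]cyclobutane-1-carboxylate (all-trans; cyclobutane C1, C2, C3, C4 = tetralin C2, C1, C4, C3)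
Conditions: (S)-diphenylprolinol-derived B-(o-tolyl)oxazaborolidine·HNTf2 (25–50 mol %), [Ir(ppy)2(dtbbpy)]PF6 (1 mol %), 6 (3 equiv, excess recovered), CH2Cl2, −40 °C, 450 nm LEDs
Reagents that add atoms: none
Why: Proposed new method: the protonated oxazaborolidine binds the ester carbonyl of 2, and energy transfer from the excited iridium complex, chosen too low in triplet energy to excite free 2 or 6 at a useful rate, reaches only this complex; the α-carbon C2 of the triplet then bonds to the non-benzylic alkene carbon C3 of 6, and the triplet 1,4-diradical, with both spins benzylic at C1 and C4, crosses to the singlet and joins C1 to C4. The closest known reaction is the oxazaborolidine/iridium co-catalysed triplet [2+2] cycloaddition of cinnamate esters with terminal styrenes; new is the 1,2-disubstituted styrene, for which the sensitised head-to-head dimerisation of cinnamates to all-trans truxinates shows that a cinnamate triplet does add to a β-substituted aryl alkene. The cyclobutane, the only ring formed, closes stepwise by recombination of the 1,4-diradical and not in a concerted way. C2 is set by the catalyst, whose aryl groups cover one face of the bound enoate; C3 is set relative to C2 in the same bond formation by an approach that keeps CH2OTBS away from the complexed ester, while diradicals of the other relative configuration could close only to a ring with cis neighbours and should rather fall apart to the alkenes; C1 and C4 are set in the closure, before which rotation about C1–C2 and C3–C4 lets each aryl group turn trans to both of its neighbours. The step needs cross- over homo-coupling, head-to-head orientation, the 2,3-trans relation and one enantiomer: selective excitation of bound 2 together with the excess of the more electron-rich alkene 6 towards the electrophilic α-carbonyl radical secures the first, the doubly benzylic diradical the second, and the factors just named the last two. The silyl ether and the hindered aryl pivalate of 6 are poor Lewis bases, so the acid stays on 2, and the acylated para-oxygen keeps 6 from acid-induced oligomerisation.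

Step 5
Reactants: 7 all-trans cyclobutane
Product: 8 methyl (1S,2R,3R)-1-[4-(benzyloxy)-3-methoxyphenyl]-3-{[(tert-butyldimethylsilyl)oxy]methyl}-6,8-dimethoxy-7-(pivaloyloxy)-1,2,3,4-tetrahydronaphthalene-2-carboxylate
Conditions: 9-mesityl-10-methylacridinium BF4 (5 mol %), PhSSPh (10 mol %), ClCH2CH2Cl (0.02 M), 450 nm LEDs, rt, N2
Reagents that add atoms: none
Why: Proposed new method: the excited acridinium oxidises the benzyloxy(methoxy)phenyl ring, the more electron-rich arene of 7, and the radical cation sheds ring strain by breaking the doubly benzylic C1–C4 bond with the charge at C1 (para-alkoxybenzyl) and the spin at C4 (whose ring offers only meta-methoxy groups and an acylated para-oxygen); C8a, one of two equivalent positions ortho and para to methoxy, attacks C1 in a Friedel–Crafts closure through a half-chair that places the aryl group pseudo-equatorial and trans to the C2 ester, which sets C1 as S; the proton lost on rearomatisation and the electron held by the acridinyl radical are passed on through the PhS•/PhSH couple and C4 receives its hydrogen atom from PhSH, so the step is a redox-neutral isomerisation; an acid trigger is avoided because a Lewis acid on the ester would polarise the vicinal donor–acceptor bond C1–C2 instead; the closest known reactions are the acridinium/disulfide formal [4+2] union of two styrenes to 1-aryltetralins, which runs through the same 1,4-distonic radical cation, and the electron-transfer-induced rearrangement of 1,2-diarylcyclobutanes to 1-aryltetralins.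

Step 6
Reactants: 8 tetralin ester
Product: 9 (1S,2R,3R)-1-[4-(benzyloxy)-3-methoxyphenyl]-3-{[(tert-butyldimethylsilyl)oxy]methyl}-2-(hydroxymethyl)-6,8-dimethoxy-1,2,3,4-tetrahydronaphthalen-7-ol
Conditions: LiAlH4 (4 equiv), THF, 0 °C to rt; aq. Rochelle salt
Reagents that add atoms: none
Why: LiAlH4 reduction takes the C9 ester to the primary alcohol and cleaves the aryl pivalate in the same operation, while the benzyl ether, the silyl ether and the all-equatorial stereotriad should be untouched.

Step 7
Reactants: 9 TBS ether benzyl ether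
Product: 11 (+)-8-methoxyisolariciresinol, via benzyl ether triol 10 (not isolated)
Conditions: HCl (0.1 M in MeOH), rt; then 10% Pd/C, H2 (1 atm), same flask
Reagents that add atoms: none
Why: Acid-catalysed methanolysis of a primary TBS ether followed by catalytic hydrogenolysis of an aryl benzyl ether are standard deprotections, and the tetralin is stable to dilute acid and carries no other reducible group.

Compound list
1 | 4-(benzyloxy)-3-methoxybenzaldehyde | COc1cc(C=O)ccc1OCc1ccccc1 | starting material
2 | methyl (E)-O-benzylferulate | COC(=O)/C=C/c1ccc(OCc2ccccc2)c(OC)c1 | intermediate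
3 | 4-bromo-2,6-dimethoxyphenol | COc1cc(Br)cc(OC)c1O | starting material
4 | 4-bromo-2,6-dimethoxyphenyl pivalate | COc1cc(Br)cc(OC)c1OC(=O)C(C)(C)C | intermediate
5 | (E)-3-(tert-butyldimethylsilyloxy)prop-1-enylboronic acid pinacol ester | CC(C)(C)[Si](C)(C)OC/C=C/B1OC(C)(C)C(C)(C)O1 | starting material
6 | (E)-sinapyl alcohol, primary TBS ether, phenol pivalate | COc1cc(/C=C/CO[Si](C)(C)C(C)(C)C)cc(OC)c1OC(=O)C(C)(C)C | intermediate
7 | all-trans (1R,2S,3S,4R)-cyclobutane with C9 methyl ester and C9' silyl ether | COc1cc([C@H]2[C@H](c3cc(OC)c(OC(=O)C(C)(C)C)c(OC)c3)[C@@H](CO[Si](C)(C)C(C)(C)C)[C@@H]2C(=O)OC)ccc1OCc1ccccc1 | intermediate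
8 | (1S,2R,3R)-tetralin 2-carboxylate, fully protected | COc1cc([C@H]2c3c(cc(OC)c(OC(=O)C(C)(C)C)c3OC)C[C@@H](CO[Si](C)(C)C(C)(C)C)[C@@H]2C(=O)OC)ccc1OCc1ccccc1 | intermediate
9 | (1S,2R,3R)-tetralin with C9 alcohol, C7 phenol, C9' TBS ether and guaiacyl benzyl ether | COc1cc([C@H]2c3c(cc(OC)c(O)c3OC)C[C@@H](CO[Si](C)(C)C(C)(C)C)[C@@H]2CO)ccc1OCc1ccccc1 | intermediate
10 | 4'-O-benzyl-8-methoxyisolariciresinol (benzyl ether triol) | COc1cc([C@H]2c3c(cc(OC)c(O)c3OC)C[C@@H](CO)[C@@H]2CO)ccc1OCc1ccccc1 | intermediate
11 | (+)-8-methoxyisolariciresinol, (1S,2R,3R) | COc1cc([C@H]2c3c(cc(OC)c(O)c3OC)C[C@@H](CO)[C@@H]2CO)ccc1O | target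

Total step count: 7. Longest linear sequence: 6 steps (3 → 4 → 6 → 7 → 8 → 9 → 11).

Steps most likely to fail

Step 4 (labelled).
- Risks: The 1,4-diradical may fragment back to the alkenes faster than it closes, so that only E/Z scrambling of the alkene occurs. Homodimerisation of the ferulate may compete. Facial discrimination may be weak with a 1,2-disubstituted alkene.
- Fallback: It sets out from 1, returns at 11, and builds ring B without a cyclobutane, by known reactions only.
- Commercial 4-(benzyloxy)-3,5-dimethoxybenzaldehyde undergoes Stobbe condensation with dimethyl succinate (NaOMe, MeOH, reflux) to the (E)-arylidene half-ester F1.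
- Rhodium-catalysed asymmetric hydrogenation with a C2-symmetric bis(phospholane) ligand of the appropriate hand gives the (R)-benzylsuccinic half-ester F2.
- Reduction of the ester group of its potassium salt with Ca(BH4)2, followed by acidification, closes the (R)-β-benzylbutyrolactone F3.
- The lithium enolate of F3 (LiHMDS, THF, −78 °C) adds to aldehyde 1 anti to the benzyl group to give the aldol adduct F4, as both carbinol epimers.
- TFA in CH2Cl2 ionises either epimer, and C8a captures the cation in a Friedel–Crafts cyclisation to the trans,trans tetralin lactone F5.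
- LiAlH4 opens the lactone to the bis-benzyl ether diol F6, and hydrogenolysis (H2, Pd/C) gives 11.

Step 5 (labelled).
- Risks: The opened radical cation may undergo cycloreversion to the two alkenes. It may lose the C2 proton to give an open-chain cinnamate, or C1 may be captured by the silyl ether oxygen. The benzyl group may be lost oxidatively.
- Fallback: It sets out from 7, returns at 11, and divides the isomerisation into a reduction and an oxidation that are each known.
- Catalytic hydrogenolysis (H2, 5 bar, Pd/C, EtOAc/AcOH, 50 °C) cleaves the strained doubly benzylic C1–C4 bond, as known for 1,2-diarylcyclobutanes. It also removes the benzyl ether and gives the open-chain phenol ester F7, with C2 and C3 untouched.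
- DDQ in CH2Cl2 oxidises only the ring with the free phenol to its para-quinone methide at C1. A little TFA then triggers Friedel–Crafts closure by C8a to the tetralin phenol ester F8.
- LiAlH4 gives the TBS ether bisphenol F9, and HCl in MeOH gives 11.

Step 3.
- Risks: The aqueous base may hydrolyse the aryl pivalate, and the alkenylboronate may undergo protodeboronation.
- Fallback: It sets out from 4 and returns at 6.
- A Heck reaction with acrolein diethyl acetal (Pd(OAc)2, n-Bu4NOAc, K2CO3, DMF, 90 °C) gives the cinnamaldehyde acetal F10.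
- Dilute HCl hydrolyses F10 to the pivaloylsinapaldehyde F11.
- Luche reduction (NaBH4, CeCl3, MeOH, 0 °C) gives the pivaloylsinapyl alcohol F12 without touching the aryl ester.
- TBSCl and imidazole in DMF then give 6.

Further compounds
F1 | step 4 | (E)-4-[4-(benzyloxy)-3,5-dimethoxyphenyl]-3-(methoxycarbonyl)but-3-enoic acid | COC(=O)/C(CC(=O)O)=C/c1cc(OC)c(OCc2ccccc2)c(OC)c1
F2 | step 4 | (R)-3-[4-(benzyloxy)-3,5-dimethoxybenzyl]-4-methoxy-4-oxobutanoic acid | COC(=O)[C@@H](CC(=O)O)Cc1cc(OC)c(OCc2ccccc2)c(OC)c1
F3 | step 4 | (R)-4-[4-(benzyloxy)-3,5-dimethoxybenzyl]dihydrofuran-2(3H)-one | O=C1C[C@@H](Cc2cc(OC)c(OCc3ccccc3)c(OC)c2)CO1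
F4 | step 4 | (3S,4R)-4-[4-(benzyloxy)-3,5-dimethoxybenzyl]-3-{[4-(benzyloxy)-3-methoxyphenyl](hydroxy)methyl}dihydrofuran-2(3H)-one, both carbinol epimers | O=C1OC[C@H](Cc2cc(OC)c(OCc3ccccc3)c(OC)c2)[C@H]1C(O)c1ccc(OCc2ccccc2)c(OC)c1
F5 | step 4 | (1S,2R,3R)-tetralin 2,3-trans-fused γ-lactone (C9 carbonyl, C9' OCH2), 7-O- and 4'-O-benzyl | COc1cc([C@H]2c3c(cc(OC)c(OCc4ccccc4)c3OC)C[C@H]3COC(=O)[C@H]23)ccc1OCc1ccccc1
F6 | step 4 | 7,4'-di-O-benzyl-8-methoxyisolariciresinol | COc1cc([C@H]2c3c(cc(OC)c(OCc4ccccc4)c3OC)C[C@@H](CO)[C@@H]2CO)ccc1OCc1ccccc1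
F7 | step 5 | methyl (2R,3R)-3-{[(tert-butyldimethylsilyl)oxy]methyl}-4-[3,5-dimethoxy-4-(pivaloyloxy)phenyl]-2-(4-hydroxy-3-methoxybenzyl)butanoate | COC(=O)[C@H](Cc1ccc(O)c(OC)c1)[C@H](CO[Si](C)(C)C(C)(C)C)Cc1cc(OC)c(OC(=O)C(C)(C)C)c(OC)c1
F8 | step 5 | methyl (1S,2R,3R)-3-{[(tert-butyldimethylsilyl)oxy]methyl}-1-(4-hydroxy-3-methoxyphenyl)-6,8-dimethoxy-7-(pivaloyloxy)-1,2,3,4-tetrahydronaphthalene-2-carboxylate | COc1cc([C@H]2c3c(cc(OC)c(OC(=O)C(C)(C)C)c3OC)C[C@@H](CO[Si](C)(C)C(C)(C)C)[C@@H]2C(=O)OC)ccc1O
F9 | step 5 | 9'-O-TBS-8-methoxyisolariciresinol | COc1cc([C@H]2c3c(cc(OC)c(O)c3OC)C[C@@H](CO[Si](C)(C)C(C)(C)C)[C@@H]2CO)ccc1O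
F10 | step 3 | 4-[(E)-3,3-diethoxyprop-1-en-1-yl]-2,6-dimethoxyphenyl pivalate | CCOC(/C=C/c1cc(OC)c(OC(=O)C(C)(C)C)c(OC)c1)OCC
F11 | step 3 | 2,6-dimethoxy-4-[(E)-3-oxoprop-1-en-1-yl]phenyl pivalate | COc1cc(/C=C/C=O)cc(OC)c1OC(=O)C(C)(C)C
F12 | step 3 | 4-[(E)-3-hydroxyprop-1-en-1-yl]-2,6-dimethoxyphenyl pivalate | COc1cc(/C=C/CO)cc(OC)c1OC(=O)C(C)(C)C
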